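The data were computed from invented constants; the scatter is artificial.

A small charge of catalyst, 16 mM against 3 M of starting material, gave a product in the teal run that rose and then stayed flat. We want to know what that flat stretch means for the new flasks.

| flask | starting material | catalyst | temperature | remark | time |
|---|---|---|---|---|---|
| teal | 3 M | 16 mM | 55 °C | run made earlier |  |
| delta | 3.0 M | 11 mM | 55 °C |  | 4.0 h |
| theta | 3.0 M | 11 mM | 25 °C |  | 4.0 h |
| beta | 3.0 M | 11 mM | 40 °C |  | 4.0 h |
| zeta | 3.0 M | 11 mM |  | at 55 °C until 50 min, from then on at 25 °C | 4.0 h |

teal run (percent of the starting material charged): time / min: product / % = 2.50: 9.1; 8.00: 15.4; 15.0: 15.1; 20.0: 16.0; 30.0: 16.4; 40.0: 16.2; 50.0: 16.0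

(scatter of a reading: 0.5 percentage points)

- the earlier runs do not show what temperature does; that part of a forecast is a guess
- no earlier run changes the charge of catalyst; that part of a forecast is a guess

- the flask with the highest amount of product, in percent of the starting material charged ("all alike" if they lie within 1.5 percentage points) (delta / theta / beta / zeta / all alike)
- final product, as a percentage of the starting material charged, in delta
- final product, as a percentage of the starting material charged, in theta
- final product, as a percentage of the starting material charged, in beta
- final product, as a percentage of the starting material charged, in zeta

We take the plateau as the mean of the teal readings from 20.0 min on, and the lifetime of the rise from the first reading: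

plateau = 16.1%

lifetime = 3.02 min

These are readings and carry their scatter. The flat stretch may mean an equilibrium, a dying catalyst, or a branching: the starting material may leave by a catalysed route to product and by a second route that needs no catalyst. We reckon with the branching. Then the odds of product, product over everything else, grow in proportion to the catalyst, and the constant of proportion is our selectivity factor, the plateau odds per unit of catalyst:

selectivity factor = plateau / (1 − plateau) / catalyst = 0.0120 mM⁻¹

For delta this gives

product = 11.7%

The objection is that a catalyst dying after a fixed number of turnovers gives 11.1% in delta. That lies 0.60 percentage points away, against a scatter of 0.5 points, so a reading of delta does not part these two, though it does part them from an equilibrium, for which the charge of catalyst does not matter and delta stays at the plateau.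

Zeta raises a second doubt: does any reaction remain for the cold stage? The lifetime may lengthen in proportion as the catalyst shrinks, yet even then the change at 50 min comes after

11.4 lifetimes

So with branching we expect zeta to stay at delta's value. An equilibrium may instead move on cooling, and that objection stands uncomputed.

For theta and beta the factor at lower temperature cannot be read from teal, so we give no number. The asked time is 79.6 lifetimes at teal's rate, which leaves room for a large slowing.

The forecast differs from our reckoning in delta and zeta. It gives 13% for delta, 22% for theta, 17% for beta and 15% for zeta, with theta highest, on the ground that “Cooling probably helps either way”.

The flasks give 11.5% in delta, 41.2% in theta, 22.6% in beta and 11.5% in zeta, so theta holds the most, 19 points above the forecast for it. At its change of temperature zeta already holds 0% starting material, 0% intermediate and 11.5% product.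

    starting material → intermediate (k = 5.67 × 10⁻⁴ s⁻¹, Ea = 84.0 kJ mol⁻¹)
    catalyst + intermediate → catalyst + product (k = 0.0161 M⁻¹ s⁻¹, Ea = 55.0 kJ mol⁻¹)
    intermediate → decomposed reagent (k = 2.49 × 10⁻⁴ s⁻¹, Ea = 101 kJ mol⁻¹)
    (constants at 25 °C)

Theta's own selectivity factor is 0.0638 mM⁻¹, which is 5.32 times the 0.0120 mM⁻¹ read from teal. With it, 13.4 mM of catalyst should shift theta by 4.9 points, and theta at that charge, with its temperature and time held, has moved by 5 points.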